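## Retrosynthetic overview

1. Target ⇒ last-step hydrogenolysis of a chiral benzylic pseudoester (mixed acetal) on the lactol oxygen. No bond to the stereocentre is broken, so its (S) configuration is carried from an auxiliary-resolved phthalide building block.
2. B-ring CHO ⇒ ortho-formylation of the single free position beside the B-ring phenol, once the tricyclic core exists.
3. Seven-membered dioxepinone ⇒ direct dehydrogenative phenol C–O coupling of a depside (ester first, ether second, as in the natural depside → depsidone step).
4. Depside ⇒ haematommic acid + (3S)-5,7-dihydroxy-3-[(R)-1-phenylethoxy]phthalide. The hydroxy-lactone ring ⇒ oxidation of the orsellinate methyl to CHO and spontaneous aldehyde–carboxyl ring closure.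
5. Both aromatic rings ⇒ methyl orsellinate. Ring order: five-membered acetal-lactone first, seven-membered ring second.

Assumption: the C-1 lactol is a hemiacylal that can epimerise through the ring-opened formyl acid, so it is released only in the last step under neutral aprotic conditions and the product must be kept cold, dry and free of base.

## Route

Step 1
Reactants: 1 methyl orsellinate (methyl 2,4-dihydroxy-6-methylbenzoate)
Product: 3 methyl haematommate (methyl 3-formyl-2,4-dihydroxy-6-methylbenzoate), via chloro(methoxy)methyl ether 2 (not isolated)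
Conditions: Cl2CHOMe (1.3 equiv), TiCl4 (2.5 equiv), CH2Cl2, −20 to 0 °C; then 1 M HCl
Reagents that add atoms: dichloromethyl methyl ether COC(Cl)Cl; water O
Why: Rieche formylation, in which the titanium-bound resorcinol ester is attacked by the chloro(methoxy)carbenium ion at C-3 (ortho to both oxygens) and the chloro ether 2 is hydrolysed on work-up, the minor 5-formyl isomer being removed by crystallisation.

Step 2
Reactants: 3 methyl haematommate
Product: 4 haematommic acid (3-formyl-2,4-dihydroxy-6-methylbenzoic acid)
Conditions: conc. H2SO4, 0 °C to rt; then ice–water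
Reagents that add atoms: water O
Why: AAC1 ester cleavage of a di-ortho-substituted benzoate through its acylium ion, which avoids the base and heat that decarboxylate β-resorcylic acids and leaves the formyl group untouched.

Step 3
Reactants: 1 methyl orsellinate
Product: 5 methyl 2,4-diacetoxy-6-methylbenzoate
Conditions: Ac2O, pyridine, DMAP (cat.), CH2Cl2, rt
Reagents that add atoms: acetic anhydride CC(=O)OC(C)=O
Why: DMAP-catalysed O-acetylation masks both phenols and deactivates the ring towards electrophilic bromine in the next step.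

Step 4
Reactants: 5 methyl 2,4-diacetoxy-6-methylbenzoate
Product: 7 methyl 2,4-diacetoxy-6-(dibromomethyl)benzoate, via benzylic monobromide 6 (not isolated)
Conditions: NBS (2.3 equiv), AIBN (cat.), PhCF3, hν, 85 °C
Reagents that add atoms: N-bromosuccinimide O=C1CCC(=O)N1Br
Why: Wohl–Ziegler radical bromination at the only benzylic methyl group, taken through monobromide 6 to the gem-dibromide (aldehyde oxidation level).

Step 5
Reactants: 7 methyl 2,4-diacetoxy-6-(dibromomethyl)benzoate
Product: 10 rac-3,5,7-trihydroxy-2-benzofuran-1(3H)-one, via formyl ester 8 (not isolated), via open-chain formyl acid 9 (not isolated)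
Conditions: AgNO3 (2.2 equiv), acetone–H2O, 45 °C; then 2 M HCl, 50 °C
Reagents that add atoms: water O
Why: Silver-assisted hydrolysis of the gem-dibromide gives formyl ester 8, acid hydrolysis of the acetates and the ester gives formyl acid 9, and this closes spontaneously to the lactol by ring–chain tautomerism (the aldehyde–carboxyl cyclisation of the natural pathway), racemic at this stage.

Step 6
Reactants: 10 rac-3,5,7-trihydroxy-2-benzofuran-1(3H)-one; 11 (R)-1-phenylethanol
Product: 13 (3S)-5,7-dihydroxy-3-[(1R)-1-phenylethoxy]-2-benzofuran-1(3H)-one, via (3R)-epimeric pseudoester 12 (not isolated)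
Conditions: 11 (3 equiv), PPTS (cat.), 4 Å MS, CH2Cl2, 40 °C; 13 removed by crystallisation or chromatography, the 12-rich remainder returned to the same acid conditions
Reagents that add atoms: none
Why: Acid-catalysed pseudoester (Fischer-type O,O-acetal) formation gives both C-3 epimers, which interconvert through the phthalidyl oxocarbenium ion, so the C-3 stereocentre is set by a dynamic diastereomer resolution in which the (3S,1′R) isomer 13 is taken out and the (3R) epimer 12 left in solution re-equilibrates into it.

Step 7
Reactants: 4 haematommic acid; 13 (3S)-5,7-dihydroxy-3-[(1R)-1-phenylethoxy]-2-benzofuran-1(3H)-one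
Product: 15 (3S)-7-hydroxy-1-oxo-3-[(1R)-1-phenylethoxy]-1,3-dihydro-2-benzofuran-5-yl 3-formyl-2,4-dihydroxy-6-methylbenzoate (the depside), via O-acylisourea 14 (not isolated)
Conditions: DCC (1.1 equiv), toluene–THF, 0 °C to rt
Reagents that add atoms: none
Why: Carbodiimide (Steglich-type) esterification through O-acylisourea 14 acylates the free C-5 phenol, because the C-7 hydroxyl is chelated to the lactone carbonyl and both hydroxyls of 4 are chelated to its formyl and carboxyl groups, and the neutral conditions leave the acetal stereocentre untouched.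

Step 8
Reactants: 15 the depside
Product: 17 (1S)-4,10-dihydroxy-8-methyl-3,7-dioxo-1-[(1R)-1-phenylethoxy]-1,3-dihydro-7H-isobenzofuro[4,5-b][1,4]benzodioxepine-11-carbaldehyde (the depsidone), via aryloxy-λ3-iodane 16 (not isolated)
Conditions: PhI(OAc)2 (1.05 equiv, slow addition), HFIP–CH2Cl2 (1:4), 0 °C, 5 mM
Reagents that add atoms: none
Why: Proposed new method: the B-ring C-7 hydroxyl exchanges onto iodine(III) to give iodane 16, the A-ring 2-hydroxyl held by the ester tether attacks the free para carbon (C-4 of the phthalide) through a seven-membered transition state as iodobenzene leaves, and tautomerisation of the 4-aryloxycyclohexa-2,5-dienone restores the phenol, with the A ring deactivated by its formyl and acyl groups and the acetal stereocentre remote and unaffected; the closest known reaction types are hypervalent-iodine para-oxidation of phenols with capture by an oxygen nucleophile and the manganese dioxide-mediated oxidative cyclisation of depsides to depsidones.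

Step 9
Reactants: 17 the depsidone
Product: 19 (1S)-4,10-dihydroxy-8-methyl-3,7-dioxo-1-[(1R)-1-phenylethoxy]-1,3-dihydro-7H-isobenzofuro[4,5-b][1,4]benzodioxepine-5,11-dicarbaldehyde, via 5-hydroxymethyl depsidone 18 (not isolated)
Conditions: MgCl2 (3 equiv), Et3N (6 equiv), (CH2O)n (8 equiv), THF, 65 °C; then cold 1 M HCl
Reagents that add atoms: formaldehyde C=O
Why: Casnati–Skattebøl magnesium-mediated ortho-formylation, in which the magnesium phenoxide of the C-4 hydroxyl delivers formaldehyde to its only free ortho carbon (C-5) and a second formaldehyde oxidises alkoxide 18 by hydride transfer, while the A-ring phenol conjugated to a formyl group is inert and the base-stable acetal stereocentre is not affected.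

Step 10
Reactants: 19 the 5,11-dicarbaldehyde pseudoester
Product: 20 (1S)-1,4,10-trihydroxy-8-methyl-3,7-dioxo-1,3-dihydro-7H-isobenzofuro[4,5-b][1,4]benzodioxepine-5,11-dicarbaldehyde (target)
Conditions: H2 (1 atm), 10% Pd/C, EtOAc, 0 °C, stopped at 1 equiv uptake; filter, evaporate cold
Reagents that add atoms: none
Why: Catalytic hydrogenolysis (O-debenzylation) cleaves only the benzylic C–O bond of the auxiliary, so neither C-1–O bond is broken and the (1S) lactol is released with retention, while the chelated aryl aldehydes, the diaryl ether and both lactones survive the short exposure to Pd/C.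

## Compound list

1 | methyl orsellinate (methyl 2,4-dihydroxy-6-methylbenzoate) | COC(=O)c1c(C)cc(O)cc1O | starting material
2 | methyl 3-[chloro(methoxy)methyl]-2,4-dihydroxy-6-methylbenzoate | COC(Cl)c1c(O)cc(C)c(C(=O)OC)c1O | intermediate (not isolated)
3 | methyl haematommate (methyl 3-formyl-2,4-dihydroxy-6-methylbenzoate) | COC(=O)c1c(C)cc(O)c(C=O)c1O | intermediate
4 | haematommic acid (3-formyl-2,4-dihydroxy-6-methylbenzoic acid) | Cc1cc(O)c(C=O)c(O)c1C(=O)O | intermediate
5 | methyl 2,4-diacetoxy-6-methylbenzoate | COC(=O)c1c(C)cc(OC(C)=O)cc1OC(C)=O | intermediate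
6 | methyl 2,4-diacetoxy-6-(bromomethyl)benzoate | COC(=O)c1c(CBr)cc(OC(C)=O)cc1OC(C)=O | intermediate (not isolated)
7 | methyl 2,4-diacetoxy-6-(dibromomethyl)benzoate | COC(=O)c1c(C(Br)Br)cc(OC(C)=O)cc1OC(C)=O | intermediate
8 | methyl 2,4-diacetoxy-6-formylbenzoate | COC(=O)c1c(C=O)cc(OC(C)=O)cc1OC(C)=O | intermediate (not isolated)
9 | 2-formyl-4,6-dihydroxybenzoic acid | O=Cc1cc(O)cc(O)c1C(=O)O | intermediate (not isolated)
10 | rac-3,5,7-trihydroxy-2-benzofuran-1(3H)-one | O=C1OC(O)c2cc(O)cc(O)c21 | intermediate
11 | (R)-1-phenylethanol | C[C@@H](O)c1ccccc1 | starting material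
12 | (3R)-5,7-dihydroxy-3-[(1R)-1-phenylethoxy]-2-benzofuran-1(3H)-one | Oc1cc(O)c2c(c1)[C@H](O[C@H](C)c1ccccc1)OC2=O | intermediate (not isolated)
13 | (3S)-5,7-dihydroxy-3-[(1R)-1-phenylethoxy]-2-benzofuran-1(3H)-one | Oc1cc(O)c2c(c1)[C@@H](O[C@H](C)c1ccccc1)OC2=O | intermediate
14 | O-acylisourea of haematommic acid with DCC | Cc1cc(O)c(C=O)c(O)c1C(=O)OC(=NC1CCCCC1)NC1CCCCC1 | intermediate (not isolated)
15 | (3S)-7-hydroxy-1-oxo-3-[(1R)-1-phenylethoxy]-1,3-dihydro-2-benzofuran-5-yl 3-formyl-2,4-dihydroxy-6-methylbenzoate | Cc1cc(O)c(C=O)c(O)c1C(=O)Oc1cc(O)c2c(c1)[C@@H](O[C@H](C)c1ccccc1)OC2=O | intermediate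
16 | aryloxy(acetoxy)phenyl-λ3-iodane of 15 at the C-7 oxygen | Cc1cc(O)c(C=O)c(O)c1C(=O)Oc1cc(O[I](OC(C)=O)c2ccccc2)c2c(c1)[C@@H](O[C@H](C)c1ccccc1)OC2=O | intermediate (not isolated)
17 | (1S)-4,10-dihydroxy-8-methyl-3,7-dioxo-1-[(1R)-1-phenylethoxy]-1,3-dihydro-7H-isobenzofuro[4,5-b][1,4]benzodioxepine-11-carbaldehyde | Cc1cc(O)c(C=O)c2c1C(=O)Oc1cc(O)c3c(c1O2)[C@@H](O[C@H](C)c1ccccc1)OC3=O | intermediate
18 | (1S)-4,10-dihydroxy-5-(hydroxymethyl)-8-methyl-3,7-dioxo-1-[(1R)-1-phenylethoxy]-1,3-dihydro-7H-isobenzofuro[4,5-b][1,4]benzodioxepine-11-carbaldehyde | Cc1cc(O)c(C=O)c2c1C(=O)Oc1c(CO)c(O)c3c(c1O2)[C@@H](O[C@H](C)c1ccccc1)OC3=O | intermediate (not isolated)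
19 | (1S)-4,10-dihydroxy-8-methyl-3,7-dioxo-1-[(1R)-1-phenylethoxy]-1,3-dihydro-7H-isobenzofuro[4,5-b][1,4]benzodioxepine-5,11-dicarbaldehyde | Cc1cc(O)c(C=O)c2c1C(=O)Oc1c(C=O)c(O)c3c(c1O2)[C@@H](O[C@H](C)c1ccccc1)OC3=O | intermediate
20 | (1S)-1,4,10-trihydroxy-8-methyl-3,7-dioxo-1,3-dihydro-7H-isobenzofuro[4,5-b][1,4]benzodioxepine-5,11-dicarbaldehyde | Cc1cc(O)c(C=O)c2c1C(=O)Oc1c(C=O)c(O)c3c(c1O2)[C@@H](O)OC3=O | target

## Step count and risks

Total step count: 10.
Longest linear sequence: 8 steps (steps 3, 4, 5, 6, 7, 8, 9, 10 from methyl orsellinate 1).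

The three steps most likely to fail:

**Step 8 (dehydrogenative C–O ring closure).** The risks are oxidation of the A ring instead of the B ring, attack at the ortho carbon instead of the para carbon, and over-oxidation of the product to a quinone with loss of the new aryl ether. The fallback moves the oxidation to the monomer as a halogenation and closes the ring by copper catalysis. It sets out from 13: NBS in MeCN at 0 °C brominates C-4, para to the chelated C-7 hydroxyl, to give (3S)-4-bromo-5,7-dihydroxy-3-[(1R)-1-phenylethoxy]-2-benzofuran-1(3H)-one F1. DCC coupling with 4, as in step 7, gives the bromo depside (3S)-4-bromo-7-hydroxy-1-oxo-3-[(1R)-1-phenylethoxy]-1,3-dihydro-2-benzofuran-5-yl 3-formyl-2,4-dihydroxy-6-methylbenzoate F2. An intramolecular Ullmann etherification (CuI, N,N-dimethylglycine, Cs2CO3, dioxane, 90 °C) then comes back to the route at 17.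

**Step 9 (late ortho-formylation).** The risks are a sluggish reaction of the lactone-chelated phenoxide and opening of the depsidone ester or the pseudoester by magnesium alkoxides. The fallback installs the carbon at the alcohol level under non-basic conditions and oxidises afterwards. It sets out from 17: phenylboronic acid and paraformaldehyde (cat. propionic acid, toluene, reflux, water removal; Nagata ortho-hydroxymethylation) give the 2-phenyl-4H-1,3,2-benzodioxaborin bridging O-4 and C-5 of the depsidone F3. Transesterification with propane-1,3-diol releases the hydroxymethyl compound 18, now isolated. MnO2 in CH2Cl2 oxidises this salicylic alcohol to the aldehyde and comes back to the route at 19.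

**Step 10 (release of the lactol).** The risks are reduction of an aryl aldehyde, slow cleavage of the secondary benzylic ether, and epimerisation of the free lactol during isolation. The fallback replaces hydrogenolysis by Lewis-acid dealkylation at the auxiliary carbon. It sets out from 19: BCl3 with pentamethylbenzene as cation scavenger (CH2Cl2, −78 °C, cold aqueous quench) ionises the auxiliary at its own benzylic carbon, again without breaking a C-1–O bond, and comes back to the route at 20. This fallback makes no new compound (F0).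

## Further compounds

F1 | step 8 | (3S)-4-bromo-5,7-dihydroxy-3-[(1R)-1-phenylethoxy]-2-benzofuran-1(3H)-one | Oc1cc(O)c2c(c1Br)[C@@H](O[C@H](C)c1ccccc1)OC2=O
F2 | step 8 | (3S)-4-bromo-7-hydroxy-1-oxo-3-[(1R)-1-phenylethoxy]-1,3-dihydro-2-benzofuran-5-yl 3-formyl-2,4-dihydroxy-6-methylbenzoate | Cc1cc(O)c(C=O)c(O)c1C(=O)Oc1cc(O)c2c(c1Br)[C@@H](O[C@H](C)c1ccccc1)OC2=O
F3 | step 9 | 2-phenyl-4H-1,3,2-benzodioxaborin bridging O-4 and C-5 of depsidone 17 | Cc1cc(O)c(C=O)c2c1C(=O)Oc1c4COB(c5ccccc5)Oc4c3c(c1O2)[C@@H](O[C@H](C)c1ccccc1)OC3=O
F0 | step 10 | none | none
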